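(The numbers of this flask are assumed.)

Temperature is what I change from flask to flask, so I count in hours how long substrate survives at each setting.

common to all: substrate 0.050 M; partner 0.0300 M; protic impurity 0.0150 M; time 10 h

| charge | temperature |
|---|---|
| ash | 70 °C |
| oak | 100 °C |
| birch | 40 °C |
| larch | 130 °C |

- which flask leads in amount of target, in percent of the substrate charged ("all alike" within 1.5 percentage points) (ash / oak / birch / larch / all alike)
- how much target is there at the end, in percent of the substrate charged: ash
- how much target is there at the end, in percent of the substrate charged: oak
- how much target is there at the end, in percent of the substrate charged: birch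
- how much target is there at the end, in percent of the substrate charged: larch

- in percentages every species weighs as the substrate in it: one homo dimer counts as two
- for a step with 2 of a species take k times the square, and two of it per event
- all constants are for 70 °C and move with temperature by the activation energies and enthalpies

    target → over-reaction product (k1 = 8.2 × 10⁻⁶ min⁻¹, Ea1 = 118 kJ mol⁻¹)
    partner + protic impurity → quenched reagent (k2 = 0.24 L mol⁻¹ min⁻¹, Ea2 = 68.0 kJ mol⁻¹)
    substrate + partner ⇌ isomer of the product (K3 = 87 L mol⁻¹, k3 = 1.5 L mol⁻¹ min⁻¹, Ea3 = 49.0 kJ mol⁻¹, ΔH3 = 2.00 kJ mol⁻¹)
    2 substrate → homo dimer (k4 = 0.55 L mol⁻¹ min⁻¹, Ea4 = 79.0 kJ mol⁻¹)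
    substrate + partner ⇌ target (K5 = 40 L mol⁻¹, k5 = 2.6 L mol⁻¹ min⁻¹, Ea5 = 78.0 kJ mol⁻¹, ΔH5 = −2.00 kJ mol⁻¹)
    (constants at 70 °C)

Substrate and partner bind reversibly to target and to isomer, two substrate go irreversibly to homo dimer, protic impurity quenches partner, and target slowly over-reacts.

Does binding outrun dimerisation in birch? At 40 °C the dimer constant is 0.0388 L mol⁻¹ min⁻¹, so the dimer half-life at the charge is 4.30 h. Forward binding takes 0.696 h, which is faster. I therefore treat target and isomer as a resting state of substrate, in balance with the free species.

How much does that store slow the loss? In birch the binding constants are 42.8 L mol⁻¹ for target and 81.3 L mol⁻¹ for isomer, together 124 L mol⁻¹. I try [partner] at 0.0100 M, a third of its charge. The storage factor b, the pool of free substrate, target and isomer over free substrate, is then one plus the summed constants times [partner], or 2.24. Dimerisation sees free substrate, so the pool decays more slowly by b squared. I name the buffered dimer time τ: b squared over 2, the dimer constant and the charged substrate. 21.6 h The pool stands at its charge divided by one plus t/τ.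

Is the trial [partner] sound? At the end of birch, [substrate] is 0.0152 M, and the free share of partner is then 34.7%. The quench takes about 0.00220 M, less than the partner charge. The trial stands.

Target is the pool times [partner] times its constant over b, which gives 13.0% for birch. The hotter flasks need their own b, and so their own [partner]. For them I try 0.0150 M, the partner charge less the impurity charge, which is what a finished quench leaves with nothing bound; at that [partner] the lifetime of protic impurity in ash is 4.63 h, shorter than the run of 10 h. With the constants of each flask, b is 2.91 in ash, 2.95 in oak and 2.99 in larch, so τ is 2.56 h in ash, 0.284 h in oak and 0.0439 h in larch. That gives 4.21% for ash, 0.532% for oak and 0.0791% for larch, and the leader is birch.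

The forecast names birch, with 12.6% there and 3.1%, 0.45% and 0.06% in ash, oak and larch, on the ground that “it is set by the slow drains”.

The flasks give birch as leader, with 12.5% in birch, 3.20% in ash, 0.463% in oak and 0.0604% in larch.

In birch at 10.0 h the pool reads 62.8% of the charge against my 68.4%, and pool over free substrate reads 2.34 against my b of 2.24. The same birch flask read at 40 h, with the same τ of 21.6 h, should hold 35.1% in the pool, and it holds 36.8%, of which target is 7.63%.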